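**Retrosynthetic overview**
1. Target 27 comes from macrolactone 22 by PMB removal, angeloylation and desilylation; the usual plan (close the ten-membered ring by RCM or vinyl iodide–aldehyde coupling, add the lactone afterwards) is not used.
2. Key step: intramolecular Barbier allylation–lactonisation of acyclic bromo-enal 19 forms the C3a–C11a bond, closing the carbocycle and the cis-fused α-methylene-γ-lactone together and setting both ring-fusion centres.
3. 19 comes from cross-metathesis of terminal alkene 16 with methyl 2-(bromomethyl)acrylate; 16 comes from Evans–Tishchenko reduction of aldol 13, which sets the anti-1,3-diol and places the acetate on the correct oxygen in one step.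
4. 13 comes from an Ipc2B aldol of Z-enone 11 (chiral pool, Stork–Zhao iodo-olefination) with Z-enal 4 (Z alkene taken from a butenolide ring).
5. Ring order: no ring until step 15; there the ten-membered carbocycle closes first (C–C bond) and the lactone second, in the same flask.

Assumption: in the Ipc2BCl aldol of methyl ketone 11, (+)-Ipc2BCl directs attack on the Si face of aldehyde 4; if the sense is the reverse, (−)-Ipc2BCl is used and nothing else changes.

**Route**

Step 1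
Reactants: 1 3-methylfuran-2(5H)-one
Product: 2 (2Z)-4-hydroxy-N-methoxy-N,2-dimethylbut-2-enamide
Conditions: MeNHOMe·HCl, Me3Al, CH2Cl2, 0 °C to rt
Reagents that add atoms: N,O-dimethylhydroxylamine hydrochloride, CNOC.Cl
Why: Weinreb aminolysis of the lactone by the aluminium amide opens the butenolide at the acyl carbon; the ring has already fixed the Z geometry of the trisubstituted alkene.

Step 2
Reactants: 2 hydroxy Weinreb amide
Product: 3 (2Z)-4-[(tert-butyldimethylsilyl)oxy]-N-methoxy-N,2-dimethylbut-2-enamide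
Conditions: TBSCl, imidazole, CH2Cl2, 0 °C
Reagents that add atoms: tert-butyldimethylsilyl chloride, CC(C)(C)[Si](C)(C)Cl
Why: Silylation of the primary alcohol stops relactonisation and masks the future aldehyde carbon.

Step 3
Reactants: 3 silyloxy Weinreb amide
Product: 4 (2Z)-4-[(tert-butyldimethylsilyl)oxy]-2-methylbut-2-enal
Conditions: i-Bu2AlH, THF, −78 °C; aq. potassium sodium tartrate
Reagents that add atoms: none
Why: Weinreb amide reduction stops at the aldehyde through the chelated tetrahedral intermediate; at −78 °C the Z geometry is kept.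

Step 4
Reactants: 5 (2S)-but-3-ene-1,2-diol
Product: 6 (4S)-4-ethenyl-2-(4-methoxyphenyl)-1,3-dioxolane (both C2 epimers)
Conditions: 4-MeOC6H4CH(OMe)2, CSA (cat.), CH2Cl2, rt
Reagents that add atoms: 4-methoxybenzaldehyde dimethyl acetal, COC(OC)c1ccc(OC)cc1
Why: Acid-catalysed transacetalisation gives the p-methoxybenzylidene acetal without touching the chiral-pool stereocentre.

Step 5
Reactants: 6 p-methoxybenzylidene acetal
Product: 7 (2S)-2-[(4-methoxybenzyl)oxy]but-3-en-1-ol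
Conditions: i-Bu2AlH, CH2Cl2, −78 to 0 °C
Reagents that add atoms: none
Why: Regioselective reductive acetal opening; aluminium binds the less hindered primary oxygen and cleaves that C–O bond, so the PMB ether stays on the secondary oxygen.

Step 6
Reactants: 7 primary alcohol
Product: 8 (2S)-2-[(4-methoxybenzyl)oxy]but-3-enal
Conditions: Dess–Martin periodinane, NaHCO3, CH2Cl2, 0 °C
Reagents that add atoms: none
Why: Buffered Dess–Martin oxidation gives the α-alkoxy aldehyde without epimerisation or migration of the alkene; it is used crude.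

Step 7
Reactants: 8 α-alkoxy aldehyde
Product: 9 (3S,4Z)-5-iodo-3-[(4-methoxybenzyl)oxy]hexa-1,4-diene
Conditions: EtPPh3I, n-BuLi, THF, 0 °C; I2, −78 °C; NaN(SiMe3)2; then 8, −78 to −20 °C
Reagents that add atoms: ethyltriphenylphosphonium iodide, CC[P+](c1ccccc1)(c1ccccc1)c1ccccc1.[I-]; iodine, II
Why: Stork–Zhao-type Wittig iodo-olefination with the non-stabilised α-iodo ylide gives the (Z)-2-iodoalkene, iodine cis to the carbinol carbon, which fixes the second Z-trisubstituted alkene.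

Step 8
Reactants: 9 Z-vinyl iodide
Product: 11 (3Z,5S)-5-[(4-methoxybenzyl)oxy]-3-methylhepta-3,6-dien-2-one, via vinyllithium 10 (not isolated)
Conditions: t-BuLi (2.1 equiv), Et2O, −78 °C; MeC(O)N(OMe)Me, −78 to 0 °C
Reagents that add atoms: N-methoxy-N-methylacetamide, CC(=O)N(C)OC
Why: Iodine–lithium exchange proceeds with retention of alkene geometry and Weinreb acylation of the vinyllithium stops at the ketone.

Step 9
Reactants: 11 Z-enone methyl ketone, 4 Z-enal
Product: 13 (3S,4Z,8S,9Z)-11-[(tert-butyldimethylsilyl)oxy]-8-hydroxy-3-[(4-methoxybenzyl)oxy]-5,9-dimethylundeca-1,4,9-trien-6-one, via boron enolate 12 (not isolated)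
Conditions: (+)-Ipc2BCl, Et3N, Et2O, 0 °C; 4, −78 to −20 °C; H2O2, MeOH, pH 7 buffer
Reagents that add atoms: none
Why: Paterson boron aldol of a methyl ketone; kinetic enolisation occurs at the methyl group and the Ipc ligands direct Si-face attack on the enal, setting C8 as S by reagent control; the minor C8 epimer is a diastereomer and is separated.

Step 10
Reactants: 13 β-hydroxy enone
Product: 14 (2Z,4S,6S,7Z,9S)-1-[(tert-butyldimethylsilyl)oxy]-6-hydroxy-9-[(4-methoxybenzyl)oxy]-3,7-dimethylundeca-2,7,10-trien-4-yl acetate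
Conditions: MeCHO (8 equiv), SmI2 (0.3 equiv), THF, −10 °C
Reagents that add atoms: acetaldehyde, CC=O
Why: Evans–Tishchenko reduction; the samarium-bound hemiacetal of the C4 hydroxyl delivers hydride intramolecularly to the ketone through a chair, setting C6 as S (1,3-anti) and leaving the acetate on the C4 oxygen.

Step 11
Reactants: 14 hydroxy acetate
Product: 15 (2Z,4S,6S,7Z,9S)-1,6-bis[(tert-butyldimethylsilyl)oxy]-9-[(4-methoxybenzyl)oxy]-3,7-dimethylundeca-2,7,10-trien-4-yl acetate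
Conditions: TBSOTf, 2,6-lutidine, CH2Cl2, −78 °C
Reagents that add atoms: tert-butyldimethylsilyl trifluoromethanesulfonate, CC(C)(C)[Si](C)(C)OS(=O)(=O)C(F)(F)F
Why: Silylation of the secondary allylic alcohol under non-nucleophilic conditions avoids 1,3-acetyl migration.

Step 12
Reactants: 15 bis-silyl ether
Product: 16 (2Z,4S,6S,7Z,9S)-6-[(tert-butyldimethylsilyl)oxy]-1-hydroxy-9-[(4-methoxybenzyl)oxy]-3,7-dimethylundeca-2,7,10-trien-4-yl acetate
Conditions: HF·pyridine, pyridine, THF, 0 °C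
Reagents that add atoms: none
Why: Buffered fluoride desilylation cleaves the primary allylic TBS ether much faster than the hindered secondary one.

Step 13
Reactants: 16 terminal alkene, 17 methyl 2-(bromomethyl)prop-2-enoate
Product: 18 methyl (2Z,4R,5Z,7S,9S,10Z)-9-acetoxy-2-(bromomethyl)-7-[(tert-butyldimethylsilyl)oxy]-12-hydroxy-4-[(4-methoxybenzyl)oxy]-6,10-dimethyldodeca-2,5,10-trienoate
Conditions: 17 (5 equiv), second-generation Hoveyda–Grubbs catalyst (10 mol%), 1,4-benzoquinone (10 mol%), CH2Cl2, 40 °C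
Reagents that add atoms: none
Why: Cross-metathesis of the only monosubstituted alkene with a methacrylate-type partner; the trisubstituted alkenes are inert, and the thermodynamic product has CH2Br cis to C4 (2Z).

Step 14
Reactants: 18 allylic alcohol
Product: 19 methyl (2Z,4R,5Z,7S,9S,10Z)-9-acetoxy-2-(bromomethyl)-7-[(tert-butyldimethylsilyl)oxy]-4-[(4-methoxybenzyl)oxy]-6,10-dimethyl-12-oxododeca-2,5,10-trienoate
Conditions: Dess–Martin periodinane, NaHCO3, CH2Cl2, 0 °C
Reagents that add atoms: none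
Why: Buffered Dess–Martin oxidation gives the Z-enal without isomerisation and tolerates the allylic bromide.

Step 15
Reactants: 19 bromo-enal
Product: 22 (3aS,4R,5Z,7S,9S,10Z,11aR)-7-[(tert-butyldimethylsilyl)oxy]-4-[(4-methoxybenzyl)oxy]-6,10-dimethyl-3-methylidene-2-oxo-2,3,3a,4,7,8,9,11a-octahydrocyclodeca[b]furan-9-yl acetate, via allylindium species 20 (not isolated), via hydroxy ester 21 (not isolated)
Conditions: In powder (6 equiv), THF/H2O 3:1, 25 °C, slow addition to 0.002 M; then PPTS, PhMe, 40 °C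
Reagents that add atoms: none
Why: Intramolecular Barbier allylation followed by lactonisation, known for ω-formyl 2-(bromomethyl)enoates and, with CrCl2, for ten-membered germacranolide rings; the Z-allylindium reacts through a chair to give the syn adduct (cis-fused lactone), and with C4–H eclipsing the alkene (A(1,3) strain) the tethered aldehyde adds to the face on the C5 side, anti to OPMB, which sets C3a and C11a.

Step 16
Reactants: 22 PMB-protected macrolactone
Product: 23 (3aS,4R,5Z,7S,9S,10Z,11aR)-7-[(tert-butyldimethylsilyl)oxy]-4-hydroxy-6,10-dimethyl-3-methylidene-2-oxo-2,3,3a,4,7,8,9,11a-octahydrocyclodeca[b]furan-9-yl acetate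
Conditions: DDQ, CH2Cl2/pH 7 buffer, 0 °C
Reagents that add atoms: none
Why: Oxidative PMB cleavage is orthogonal to the silyl ether, the acetate and the α-methylene lactone.

Step 17
Reactants: 23 C4 alcohol, 24 angelic acid
Product: 26 (3aR,4R,5Z,7S,9S,10Z,11aR)-9-acetoxy-7-[(tert-butyldimethylsilyl)oxy]-6,10-dimethyl-3-methylidene-2-oxo-2,3,3a,4,7,8,9,11a-octahydrocyclodeca[b]furan-4-yl (2Z)-2-methylbut-2-enoate, via mixed anhydride 25 (not isolated)
Conditions: 2,4,6-Cl3C6H2COCl, Et3N, PhMe, 25 °C; then 23, 80 °C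
Reagents that add atoms: none
Why: Yamaguchi-type esterification through the preformed mixed anhydride without DMAP acylates the only free hydroxyl and avoids isomerisation of the angelate to the tiglate.

Step 18
Reactants: 26 silyl-protected angelate
Product: 27 (3aR,4R,5Z,7S,9S,10Z,11aR)-9-acetoxy-7-hydroxy-6,10-dimethyl-3-methylidene-2-oxo-2,3,3a,4,7,8,9,11a-octahydrocyclodeca[b]furan-4-yl (2Z)-2-methylbut-2-enoate
Conditions: HF·pyridine, THF, 0 °C to rt
Reagents that add atoms: none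
Why: Acidic fluoride desilylation frees the C7 hydroxyl without acyl migration or conjugate addition to the α-methylene lactone.

**Compound list**

1 | 3-methylfuran-2(5H)-one | CC1=CCOC1=O | starting material
2 | (2Z)-4-hydroxy-N-methoxy-N,2-dimethylbut-2-enamide | CON(C)C(=O)/C(C)=C\CO | intermediate
3 | (2Z)-4-[(tert-butyldimethylsilyl)oxy]-N-methoxy-N,2-dimethylbut-2-enamide | CON(C)C(=O)/C(C)=C\CO[Si](C)(C)C(C)(C)C | intermediate
4 | (2Z)-4-[(tert-butyldimethylsilyl)oxy]-2-methylbut-2-enal | O=C/C(C)=C\CO[Si](C)(C)C(C)(C)C | intermediate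
5 | (2S)-but-3-ene-1,2-diol | C=C[C@H](O)CO | starting material
6 | (4S)-4-ethenyl-2-(4-methoxyphenyl)-1,3-dioxolane (both C2 epimers) | C=C[C@H]1COC(c2ccc(OC)cc2)O1 | intermediate
7 | (2S)-2-[(4-methoxybenzyl)oxy]but-3-en-1-ol | C=C[C@H](OCc1ccc(OC)cc1)CO | intermediate
8 | (2S)-2-[(4-methoxybenzyl)oxy]but-3-enal | C=C[C@H](OCc1ccc(OC)cc1)C=O | intermediate
9 | (3S,4Z)-5-iodo-3-[(4-methoxybenzyl)oxy]hexa-1,4-diene | C=C[C@H](OCc1ccc(OC)cc1)/C=C(/C)I | intermediate
10 | [(2E,4S)-4-[(4-methoxybenzyl)oxy]hexa-2,5-dien-2-yl]lithium (lithium in place of iodine of 9; geometry kept) | C=C[C@H](OCc1ccc(OC)cc1)/C=C(/C)[Li] | intermediate (not isolated)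
11 | (3Z,5S)-5-[(4-methoxybenzyl)oxy]-3-methylhepta-3,6-dien-2-one | CC(=O)/C(C)=C\[C@@H](OCc1ccc(OC)cc1)C=C | intermediate
12 | (+)-diisopinocampheylboron enolate of 11 (O-bound at C2; new C1=C2 bond) | C=C(OB([C@H]1C[C@H]2C[C@@H]([C@@H]1C)C2(C)C)[C@H]1C[C@H]2C[C@@H]([C@@H]1C)C2(C)C)/C(C)=C\[C@@H](OCc1ccc(OC)cc1)C=C | intermediate (not isolated)
13 | (3S,4Z,8S,9Z)-11-[(tert-butyldimethylsilyl)oxy]-8-hydroxy-3-[(4-methoxybenzyl)oxy]-5,9-dimethylundeca-1,4,9-trien-6-one | CC(C)(C)[Si](C)(C)OC/C=C(/C)[C@@H](O)CC(=O)/C(C)=C\[C@@H](OCc1ccc(OC)cc1)C=C | intermediate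
14 | (2Z,4S,6S,7Z,9S)-1-[(tert-butyldimethylsilyl)oxy]-6-hydroxy-9-[(4-methoxybenzyl)oxy]-3,7-dimethylundeca-2,7,10-trien-4-yl acetate | CC(C)(C)[Si](C)(C)OC/C=C(/C)[C@@H](OC(C)=O)C[C@H](O)/C(C)=C\[C@@H](OCc1ccc(OC)cc1)C=C | intermediate
15 | (2Z,4S,6S,7Z,9S)-1,6-bis[(tert-butyldimethylsilyl)oxy]-9-[(4-methoxybenzyl)oxy]-3,7-dimethylundeca-2,7,10-trien-4-yl acetate | CC(C)(C)[Si](C)(C)OC/C=C(/C)[C@@H](OC(C)=O)C[C@H](O[Si](C)(C)C(C)(C)C)/C(C)=C\[C@@H](OCc1ccc(OC)cc1)C=C | intermediate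
16 | (2Z,4S,6S,7Z,9S)-6-[(tert-butyldimethylsilyl)oxy]-1-hydroxy-9-[(4-methoxybenzyl)oxy]-3,7-dimethylundeca-2,7,10-trien-4-yl acetate | OC/C=C(/C)[C@@H](OC(C)=O)C[C@H](O[Si](C)(C)C(C)(C)C)/C(C)=C\[C@@H](OCc1ccc(OC)cc1)C=C | intermediate
17 | methyl 2-(bromomethyl)prop-2-enoate | C=C(CBr)C(=O)OC | starting material
18 | methyl (2Z,4R,5Z,7S,9S,10Z)-9-acetoxy-2-(bromomethyl)-7-[(tert-butyldimethylsilyl)oxy]-12-hydroxy-4-[(4-methoxybenzyl)oxy]-6,10-dimethyldodeca-2,5,10-trienoate (the PMB-bearing carbon is unchanged in space; its descriptor turns from S to R by CIP ranking only) | OC/C=C(/C)[C@@H](OC(C)=O)C[C@H](O[Si](C)(C)C(C)(C)C)/C(C)=C\[C@@H](OCc1ccc(OC)cc1)/C=C(\CBr)C(=O)OC | intermediate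
19 | methyl (2Z,4R,5Z,7S,9S,10Z)-9-acetoxy-2-(bromomethyl)-7-[(tert-butyldimethylsilyl)oxy]-4-[(4-methoxybenzyl)oxy]-6,10-dimethyl-12-oxododeca-2,5,10-trienoate | O=C/C=C(/C)[C@@H](OC(C)=O)C[C@H](O[Si](C)(C)C(C)(C)C)/C(C)=C\[C@@H](OCc1ccc(OC)cc1)/C=C(\CBr)C(=O)OC | intermediate
20 | allylindium species from 19, drawn as the dibromoindium compound (indium in place of bromine on the CH2 group) | O=C/C=C(/C)[C@@H](OC(C)=O)C[C@H](O[Si](C)(C)C(C)(C)C)/C(C)=C\[C@@H](OCc1ccc(OC)cc1)/C=C(\C[In](Br)Br)C(=O)OC | intermediate (not isolated)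
21 | methyl 2-[(1R,2R,3Z,5S,7S,8Z,10R)-5-acetoxy-7-[(tert-butyldimethylsilyl)oxy]-2-hydroxy-10-[(4-methoxybenzyl)oxy]-4,8-dimethylcyclodeca-3,8-dien-1-yl]prop-2-enoate | C=C(C(=O)OC)[C@@H]1[C@H](O)/C=C(/C)[C@@H](OC(C)=O)C[C@H](O[Si](C)(C)C(C)(C)C)/C(C)=C\[C@H]1OCc2ccc(OC)cc2 | intermediate (not isolated)
22 | (3aS,4R,5Z,7S,9S,10Z,11aR)-7-[(tert-butyldimethylsilyl)oxy]-4-[(4-methoxybenzyl)oxy]-6,10-dimethyl-3-methylidene-2-oxo-2,3,3a,4,7,8,9,11a-octahydrocyclodeca[b]furan-9-yl acetate (cis-fused lactone; same spatial arrangement at C3a as in 27, descriptor S by CIP ranking only) | C=C1C(=O)O[C@@H]2/C=C(/C)[C@@H](OC(C)=O)C[C@H](O[Si](C)(C)C(C)(C)C)/C(C)=C\[C@@H](OCc3ccc(OC)cc3)[C@H]12 | intermediate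
23 | (3aS,4R,5Z,7S,9S,10Z,11aR)-7-[(tert-butyldimethylsilyl)oxy]-4-hydroxy-6,10-dimethyl-3-methylidene-2-oxo-2,3,3a,4,7,8,9,11a-octahydrocyclodeca[b]furan-9-yl acetate | C=C1C(=O)O[C@@H]2/C=C(/C)[C@@H](OC(C)=O)C[C@H](O[Si](C)(C)C(C)(C)C)/C(C)=C\[C@@H](O)[C@H]12 | intermediate
24 | angelic acid ((2Z)-2-methylbut-2-enoic acid) | C/C=C(/C)C(=O)O | starting material
25 | (2Z)-2-methylbut-2-enoic 2,4,6-trichlorobenzoic anhydride | C/C=C(/C)C(=O)OC(=O)c1c(Cl)cc(Cl)cc1Cl | intermediate (not isolated)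
26 | (3aR,4R,5Z,7S,9S,10Z,11aR)-9-acetoxy-7-[(tert-butyldimethylsilyl)oxy]-6,10-dimethyl-3-methylidene-2-oxo-2,3,3a,4,7,8,9,11a-octahydrocyclodeca[b]furan-4-yl (2Z)-2-methylbut-2-enoate | C=C1C(=O)O[C@@H]2/C=C(/C)[C@@H](OC(C)=O)C[C@H](O[Si](C)(C)C(C)(C)C)/C(C)=C\[C@@H](OC(=O)/C(C)=C\C)[C@H]12 | intermediate
27 | (3aR,4R,5Z,7S,9S,10Z,11aR)-9-acetoxy-7-hydroxy-6,10-dimethyl-3-methylidene-2-oxo-2,3,3a,4,7,8,9,11a-octahydrocyclodeca[b]furan-4-yl (2Z)-2-methylbut-2-enoate (CNP0319825.3) | C=C1C(=O)O[C@@H]2/C=C(/C)[C@@H](OC(C)=O)C[C@H](O)/C(C)=C\[C@@H](OC(=O)/C(C)=C\C)[C@H]12 | target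

**Step count and risk**

Total steps: 18. Longest linear sequence: 15 steps (5 to 27, steps 4 to 18); the branch from 1 adds 3 steps before the union in step 9.

Most likely to fail, first: step 15. The ten-membered ring may lose to oligomers or to protonolysis of the allylindium, and the facial sense at C3a/C11a rests on a conformational argument, not on precedent. Fallback: setting out from 18, Pd2(dba)3-catalysed borylation with B2pin2 replaces the bromide and gives the allylboronate alcohol F1. Dess–Martin oxidation gives the allylboronate aldehyde F2. F2 is a stable, isolable allyl donor that cannot be protonated or homocoupled, and it is cyclised at high dilution with Sc(OTf)3 (cat.) in toluene by intramolecular allylboration through a closed chair. Lactonisation on work-up returns to the route at 22.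

Second: step 13. The terminal alkene sits on a hindered, doubly allylic carbon and the acrylate partner is 1,1-disubstituted, so cross-metathesis may stall. Fallback: setting out from 15, cross-metathesis with the far more reactive methyl acrylate (same catalyst) gives the (E)-enoate F3. Conjugate addition of PhSLi/Me3Al and trapping of the enolate with CH2O gives the β-phenylsulfanyl α-hydroxymethyl ester F4. NaIO4 oxidation and thermal sulfoxide elimination give the 2-(hydroxymethyl)enoate F5. CBr4/PPh3, with LiBr to equilibrate to the Z-bromide, gives the allylic bromide F6. CSA in MeOH at 0 °C then removes the primary silyl group and returns to the route at 18.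

Third: step 9. Reagent control with a methyl ketone is moderate, the Z-enal and Z-enone can isomerise, and γ-deprotonation of 11 would erase the PMB-bearing centre. Fallback: setting out from 4, aldol addition of doubly deprotonated (S)-2-hydroxy-1,2,2-triphenylethyl acetate (LiN(i-Pr)2, then MgBr2, −100 °C) gives the auxiliary ester F7 with the carbinol centre set by the auxiliary. LiOH hydrolysis gives the β-hydroxy acid F8, and MeNHOMe·HCl/EDC gives the β-hydroxy Weinreb amide F9. F9 is deprotonated with i-PrMgCl and treated with vinyllithium 10 (made from 9 as in step 8), which forms the enone directly and returns to the route at 13 without any enolisation of 11.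

Further compounds
F1 | step 15 | methyl (2E,4R,5Z,7S,9S,10Z)-9-acetoxy-7-[(tert-butyldimethylsilyl)oxy]-12-hydroxy-4-[(4-methoxybenzyl)oxy]-6,10-dimethyl-2-[(4,4,5,5-tetramethyl-1,3,2-dioxaborolan-2-yl)methyl]dodeca-2,5,10-trienoate | OC/C=C(/C)[C@@H](OC(C)=O)C[C@H](O[Si](C)(C)C(C)(C)C)/C(C)=C\[C@@H](OCc1ccc(OC)cc1)/C=C(\CB1OC(C)(C)C(C)(C)O1)C(=O)OC
F2 | step 15 | methyl (2E,4R,5Z,7S,9S,10Z)-9-acetoxy-7-[(tert-butyldimethylsilyl)oxy]-4-[(4-methoxybenzyl)oxy]-6,10-dimethyl-12-oxo-2-[(4,4,5,5-tetramethyl-1,3,2-dioxaborolan-2-yl)methyl]dodeca-2,5,10-trienoate | O=C/C=C(/C)[C@@H](OC(C)=O)C[C@H](O[Si](C)(C)C(C)(C)C)/C(C)=C\[C@@H](OCc1ccc(OC)cc1)/C=C(\CB1OC(C)(C)C(C)(C)O1)C(=O)OC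
F3 | step 13 | methyl (2E,4S,5Z,7S,9S,10Z)-9-acetoxy-7,12-bis[(tert-butyldimethylsilyl)oxy]-4-[(4-methoxybenzyl)oxy]-6,10-dimethyldodeca-2,5,10-trienoate | CC(C)(C)[Si](C)(C)OC/C=C(/C)[C@@H](OC(C)=O)C[C@H](O[Si](C)(C)C(C)(C)C)/C(C)=C\[C@@H](OCc1ccc(OC)cc1)/C=C/C(=O)OC
F4 | step 13 | methyl (4R,5Z,7S,9S,10Z)-9-acetoxy-7,12-bis[(tert-butyldimethylsilyl)oxy]-2-(hydroxymethyl)-4-[(4-methoxybenzyl)oxy]-6,10-dimethyl-3-(phenylsulfanyl)dodeca-5,10-dienoate (mixture at C2 and C3) | CC(C)(C)[Si](C)(C)OC/C=C(/C)[C@@H](OC(C)=O)C[C@H](O[Si](C)(C)C(C)(C)C)/C(C)=C\[C@@H](OCc1ccc(OC)cc1)C(Sc1ccccc1)C(CO)C(=O)OC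
F5 | step 13 | methyl (2E,4R,5Z,7S,9S,10Z)-9-acetoxy-7,12-bis[(tert-butyldimethylsilyl)oxy]-2-(hydroxymethyl)-4-[(4-methoxybenzyl)oxy]-6,10-dimethyldodeca-2,5,10-trienoate | CC(C)(C)[Si](C)(C)OC/C=C(/C)[C@@H](OC(C)=O)C[C@H](O[Si](C)(C)C(C)(C)C)/C(C)=C\[C@@H](OCc1ccc(OC)cc1)/C=C(\CO)C(=O)OC
F6 | step 13 | methyl (2Z,4R,5Z,7S,9S,10Z)-9-acetoxy-2-(bromomethyl)-7,12-bis[(tert-butyldimethylsilyl)oxy]-4-[(4-methoxybenzyl)oxy]-6,10-dimethyldodeca-2,5,10-trienoate | CC(C)(C)[Si](C)(C)OC/C=C(/C)[C@@H](OC(C)=O)C[C@H](O[Si](C)(C)C(C)(C)C)/C(C)=C\[C@@H](OCc1ccc(OC)cc1)/C=C(\CBr)C(=O)OC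
F7 | step 9 | (1S)-2-hydroxy-1,2,2-triphenylethyl (3S,4Z)-6-[(tert-butyldimethylsilyl)oxy]-3-hydroxy-4-methylhex-4-enoate | CC(C)(C)[Si](C)(C)OC/C=C(/C)[C@@H](O)CC(=O)O[C@@H](c1ccccc1)C(O)(c1ccccc1)c1ccccc1
F8 | step 9 | (3S,4Z)-6-[(tert-butyldimethylsilyl)oxy]-3-hydroxy-4-methylhex-4-enoic acid | CC(C)(C)[Si](C)(C)OC/C=C(/C)[C@@H](O)CC(O)=O
F9 | step 9 | (3S,4Z)-6-[(tert-butyldimethylsilyl)oxy]-3-hydroxy-N-methoxy-N,4-dimethylhex-4-enamide | CC(C)(C)[Si](C)(C)OC/C=C(/C)[C@@H](O)CC(=O)N(C)OC
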